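**Plan**

- Retrosynthesis: the 7-O–ethyl and 8'-O–methyl bonds are cut first. Ring A is then cut at C8a–C8, C7–C8, C5–C6 and C4a–C5, leaving a 2-diazoacetyl-4-pyranone (ring C with C4a, C8a and the future C5 and C8) and ethoxyacetylene (C6 and C7). The C3–C1' bond leads back to a kojic acid triflate and a chromanyl boronate.
- Enabling feature: ring A is a resorcinol with its oxygens meta at C5 and C7, fused to pyranone ring C along C4a–C8a. C8a has only O1 and C4a as ring neighbours, so a ketene chain on C8a can close at C4a alone, and the ketene carbon arrives as C5–OH next to the C4 carbonyl.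
- Forward order: the dimethylpyran ring of the chroman is built first on 5-bromo-2-methoxyphenol; ring C is bought as kojic acid; the two are joined at C3–C1' by Suzuki coupling; the side chain is oxidised and made into the diazoketone; ring A is closed last by benzannulation; BBr3 then frees the phenols.
- Stereochemistry: the target has no stereocentre and no configured double bond, so none has to be set.

Key step: step 11

Assumption: ethoxyacetylene is used as its commercial solution in hexanes, and light of about 450 nm is taken to be absorbed by the diazoketone chromophore only.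

**Route**

Step 1
Reactants: 1 5-bromo-2-methoxyphenol; 2 3-chloro-3-methylbut-1-yne
Product: 3 4-bromo-1-methoxy-2-[(2-methylbut-3-yn-2-yl)oxy]benzene
Conditions: K2CO3, KI (cat.), CuI (cat.), acetone, reflux
Reagents that add atoms: none
Why: Copper-assisted Williamson-type O-alkylation of the phenoxide with a tertiary propargylic chloride should give the 1,1-dimethylpropargyl aryl ether, the usual precursor of 2,2-dimethylchromenes.

Step 2
Reactants: 3 4-bromo-1-methoxy-2-[(2-methylbut-3-yn-2-yl)oxy]benzene
Product: 4 5-bromo-8-methoxy-2,2-dimethyl-2H-chromene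
Conditions: N,N-diethylaniline, 190 °C
Reagents that add atoms: none
Why: Aryl propargyl ether Claisen rearrangement, 1,5-hydrogen shift and oxa-6π electrocyclisation should give the chromene, and because the methoxy group blocks one ortho position the new C–C bond can form only next to bromine, which puts Br at C5 and OMe at C8.

Step 3
Reactants: 4 5-bromo-8-methoxy-2,2-dimethyl-2H-chromene
Product: 5 2-(8-methoxy-2,2-dimethyl-2H-chromen-5-yl)-4,4,5,5-tetramethyl-1,3,2-dioxaborolane
Conditions: B2pin2, PdCl2(dppf) (3 mol %), KOAc, 1,4-dioxane, 90 °C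
Reagents that add atoms: bis(pinacolato)diboron, CC1(C)OB(OC1(C)C)B1OC(C)(C)C(C)(C)O1
Why: Miyaura borylation of an aryl bromide tolerates the ortho alkenyl substituent and the aryl ethers, and exchanging bromine for boron at this point removes the risk of hydrodebromination in the next step.

Step 4
Reactants: 5 2-(8-methoxy-2,2-dimethyl-2H-chromen-5-yl)-4,4,5,5-tetramethyl-1,3,2-dioxaborolane
Product: 6 2-(8-methoxy-2,2-dimethylchroman-5-yl)-4,4,5,5-tetramethyl-1,3,2-dioxaborolane
Conditions: H2 (1 atm), 10% Pd/C, EtOAc, rt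
Reagents that add atoms: none
Why: Catalytic hydrogenation of the styrene-type C3=C4 bond of a 2H-chromene is routine and leaves the aryl–boron bond and the ring ether intact.

Step 5
Reactants: 7 kojic acid (5-hydroxy-2-(hydroxymethyl)-4H-pyran-4-one)
Product: 8 2-{[(tert-butyldimethylsilyl)oxy]methyl}-5-hydroxy-4H-pyran-4-one
Conditions: TBSCl (1.05 equiv), imidazole, DMF, 0 °C to rt
Reagents that add atoms: tert-butyldimethylsilyl chloride, CC(C)(C)[Si](C)(C)Cl
Why: Selective silylation of the primary alcohol is expected because any silyl ether formed on the acidic enolic 5-OH is labile and is hydrolysed on aqueous work-up.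

Step 6
Reactants: 8 2-{[(tert-butyldimethylsilyl)oxy]methyl}-5-hydroxy-4H-pyran-4-one
Product: 9 6-{[(tert-butyldimethylsilyl)oxy]methyl}-4-oxo-4H-pyran-3-yl trifluoromethanesulfonate
Conditions: PhNTf2 (1.1 equiv), Et3N, CH2Cl2, 0 °C to rt
Reagents that add atoms: N-phenylbis(trifluoromethanesulfonimide), O=S(=O)(N(c1ccccc1)S(=O)(=O)C(F)(F)F)C(F)(F)F
Why: O-Triflation of a phenol-like enol with PhNTf2 and an amine base is mild enough to leave the silyl ether and the pyranone untouched.

Step 7
Reactants: 9 6-{[(tert-butyldimethylsilyl)oxy]methyl}-4-oxo-4H-pyran-3-yl trifluoromethanesulfonate; 6 2-(8-methoxy-2,2-dimethylchroman-5-yl)-4,4,5,5-tetramethyl-1,3,2-dioxaborolane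
Product: 10 2-{[(tert-butyldimethylsilyl)oxy]methyl}-5-(8-methoxy-2,2-dimethylchroman-5-yl)-4H-pyran-4-one
Conditions: PdCl2(dppf) (5 mol %), K3PO4, 1,4-dioxane/H2O 9:1, 70 °C
Reagents that add atoms: none
Why: Suzuki–Miyaura coupling should form the C3–C1' bond, since zerovalent palladium adds readily to the enol triflate next to the pyranone carbonyl and 5-triflates of O-silylated kojic acid are established partners in such couplings.

Step 8
Reactants: 10 2-{[(tert-butyldimethylsilyl)oxy]methyl}-5-(8-methoxy-2,2-dimethylchroman-5-yl)-4H-pyran-4-one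
Product: 11 2-(hydroxymethyl)-5-(8-methoxy-2,2-dimethylchroman-5-yl)-4H-pyran-4-one
Conditions: 1 M aq HCl, THF, rt
Reagents that add atoms: none
Why: Acid hydrolysis of a primary silyl ether is fast under conditions to which the pyranone, the aryl methyl ether and the chroman are inert.

Step 9
Reactants: 11 2-(hydroxymethyl)-5-(8-methoxy-2,2-dimethylchroman-5-yl)-4H-pyran-4-one
Product: 12 5-(8-methoxy-2,2-dimethylchroman-5-yl)-4-oxo-4H-pyran-2-carboxylic acid
Conditions: TEMPO (0.2 equiv), PhI(OAc)2 (2.5 equiv), MeCN/H2O 1:1, rt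
Reagents that add atoms: water, O
Why: Oxoammonium-mediated (TEMPO) oxidation takes the activated primary alcohol through the readily hydrated electron-poor aldehyde to the acid, in parallel with the known oxidation of 5-O-protected kojic acids to comenic acids, and without a free phenol the arene is not attacked.

Step 10
Reactants: 12 5-(8-methoxy-2,2-dimethylchroman-5-yl)-4-oxo-4H-pyran-2-carboxylic acid
Product: 14 2-(2-diazoacetyl)-5-(8-methoxy-2,2-dimethylchroman-5-yl)-4H-pyran-4-one, via acid chloride 13 (not isolated)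
Conditions: (COCl)2, DMF (cat.), CH2Cl2, 0 °C to rt, evaporate; then TMSCHN2 (2.2 equiv), THF/MeCN 1:1, 0 °C to rt, concentrate and chromatograph
Reagents that add atoms: (trimethylsilyl)diazomethane, C[Si](C)(C)C=[N+]=[N-] (diazomethyl carbon and both nitrogens of 14); oxalyl chloride, O=C(Cl)C(=O)Cl (chlorine of 13 only)
Why: Acid chloride formation followed by C-acylation of the silylated diazoalkane with loss of the silyl group (the first stage of an Arndt–Eistert sequence) is the standard entry to diazomethyl ketones, and the acyl chloride is far more electrophilic than the pyranone enone.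

Step 11
Reactants: 14 2-(2-diazoacetyl)-5-(8-methoxy-2,2-dimethylchroman-5-yl)-4H-pyran-4-one; 15 ethoxyacetylene
Product: 19 7-ethoxy-5-hydroxy-3-(8-methoxy-2,2-dimethylchroman-5-yl)-4H-chromen-4-one, via pyranonylketene 16 (not isolated), via 3-ethoxy-4-pyranonylcyclobutenone 17 (not isolated), via dienylketene 18 (not isolated)
Conditions: 15 (5 equiv), degassed ClCH2CH2Cl (0.05 M), blue LEDs (450 nm), rt, until N2 evolution ends; then 80 °C in the dark
Reagents that add atoms: none
Why: Proposed new method: Light expels N2 from 14 and the Wolff 1,2-shift moves pyranone carbon C8a onto the former diazo carbon (C8–C8a) to give ketene 16; ethoxyacetylene then adds (2+2), its nucleophilic CH carbon bonding to the ketene carbonyl carbon (C5–C6) and its oxygen-bearing carbon to the ketene CH (C7–C8), and the resulting cyclobutenone 17 opens reversibly on heating (4π, C5–C8 cleaved) to dienylketene 18. Ring A closes by a 6π electrocyclisation in which the ketene carbon C5 bonds to C4a of the pyranone double bond, and enolisation of the cyclohexadienone gives the phenol. The closest known chemistry is the second-generation Danheiser benzannulation of aryl, heteroaryl and alkenyl diazomethyl ketones with alkoxy- or siloxyalkynes; a 4-pyranone as the 2π partner is not documented, but its C4a=C8a bond is an enol-ether-type alkene with little aromatic stabilisation and a nucleophilic α-carbon (C4a) that is polarity-matched to the electrophilic ketene carbon. No stereocentre is formed. Two selectivities are needed: the orientation of the (2+2) step, fixed by the polarisation of the ynol ether, puts OEt at C7 and the new hydroxyl at C5, and the site of closure is unambiguous because the only carbon neighbour of C8a in ring C is C4a, the other neighbour being O1. Visible light is used so that only the diazoketone absorbs and the ultraviolet photochemistry of 4-pyranones is avoided.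

Step 12
Reactants: 19 7-ethoxy-5-hydroxy-3-(8-methoxy-2,2-dimethylchroman-5-yl)-4H-chromen-4-one
Product: 20 5,7-dihydroxy-3-(8-hydroxy-2,2-dimethylchroman-5-yl)-4H-chromen-4-one
Conditions: BBr3 (6 equiv), CH2Cl2, –78 °C to rt; then H2O
Reagents that add atoms: none
Why: BBr3 dealkylation of aryl alkyl ethers cleaves both primary ethers by bromide attack on the boron-complexed oxygens while the 5-OH is held as a borate chelate, and methoxy-2,2-dimethylchromans are routinely demethylated this way at low temperature.

**Compound list**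

1 | 5-bromo-2-methoxyphenol | COc1ccc(Br)cc1O | starting material
2 | 3-chloro-3-methylbut-1-yne | C#CC(C)(C)Cl | starting material
3 | 4-bromo-1-methoxy-2-[(2-methylbut-3-yn-2-yl)oxy]benzene | COc1ccc(Br)cc1OC(C)(C)C#C | intermediate
4 | 5-bromo-8-methoxy-2,2-dimethyl-2H-chromene | COc1ccc(Br)c2C=CC(C)(C)Oc12 | intermediate
5 | 2-(8-methoxy-2,2-dimethyl-2H-chromen-5-yl)-4,4,5,5-tetramethyl-1,3,2-dioxaborolane | COc1ccc(B2OC(C)(C)C(C)(C)O2)c2C=CC(C)(C)Oc12 | intermediate
6 | 2-(8-methoxy-2,2-dimethylchroman-5-yl)-4,4,5,5-tetramethyl-1,3,2-dioxaborolane | COc1ccc(B2OC(C)(C)C(C)(C)O2)c2CCC(C)(C)Oc12 | intermediate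
7 | kojic acid, 5-hydroxy-2-(hydroxymethyl)-4H-pyran-4-one | OCc1cc(=O)c(O)co1 | starting material
8 | 2-{[(tert-butyldimethylsilyl)oxy]methyl}-5-hydroxy-4H-pyran-4-one | CC(C)(C)[Si](C)(C)OCc1cc(=O)c(O)co1 | intermediate
9 | 6-{[(tert-butyldimethylsilyl)oxy]methyl}-4-oxo-4H-pyran-3-yl trifluoromethanesulfonate | CC(C)(C)[Si](C)(C)OCc1cc(=O)c(OS(=O)(=O)C(F)(F)F)co1 | intermediate
10 | 2-{[(tert-butyldimethylsilyl)oxy]methyl}-5-(8-methoxy-2,2-dimethylchroman-5-yl)-4H-pyran-4-one | CC(C)(C)[Si](C)(C)OCc1cc(=O)c(-c2ccc(OC)c3OC(C)(C)CCc23)co1 | intermediate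
11 | 2-(hydroxymethyl)-5-(8-methoxy-2,2-dimethylchroman-5-yl)-4H-pyran-4-one | OCc1cc(=O)c(-c2ccc(OC)c3OC(C)(C)CCc23)co1 | intermediate
12 | 5-(8-methoxy-2,2-dimethylchroman-5-yl)-4-oxo-4H-pyran-2-carboxylic acid | OC(=O)c1cc(=O)c(-c2ccc(OC)c3OC(C)(C)CCc23)co1 | intermediate
13 | 5-(8-methoxy-2,2-dimethylchroman-5-yl)-4-oxo-4H-pyran-2-carbonyl chloride | ClC(=O)c1cc(=O)c(-c2ccc(OC)c3OC(C)(C)CCc23)co1 | intermediate (not isolated)
14 | 2-(2-diazoacetyl)-5-(8-methoxy-2,2-dimethylchroman-5-yl)-4H-pyran-4-one | [N-]=[N+]=CC(=O)c1cc(=O)c(-c2ccc(OC)c3OC(C)(C)CCc23)co1 | intermediate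
15 | ethoxyacetylene | C#COCC | starting material
16 | 5-(8-methoxy-2,2-dimethylchroman-5-yl)-2-(2-oxoethenyl)-4H-pyran-4-one (pyranonylketene) | O=C=Cc1cc(=O)c(-c2ccc(OC)c3OC(C)(C)CCc23)co1 | intermediate (not isolated)
17 | 2-(2-ethoxy-4-oxocyclobut-2-en-1-yl)-5-(8-methoxy-2,2-dimethylchroman-5-yl)-4H-pyran-4-one, racemic | CCOC1=CC(=O)C1c1cc(=O)c(-c2ccc(OC)c3OC(C)(C)CCc23)co1 | intermediate (not isolated)
18 | 2-[(1E)-2-ethoxy-4-oxobuta-1,3-dien-1-yl]-5-(8-methoxy-2,2-dimethylchroman-5-yl)-4H-pyran-4-one (dienylketene, ketene and pyranone cis) | O=C=C/C(OCC)=C\c1cc(=O)c(-c2ccc(OC)c3OC(C)(C)CCc23)co1 | intermediate (not isolated)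
19 | 7-ethoxy-5-hydroxy-3-(8-methoxy-2,2-dimethylchroman-5-yl)-4H-chromen-4-one | CCOc1cc(O)c2c(c1)occ(-c1ccc(OC)c3OC(C)(C)CCc13)c2=O | intermediate
20 | 5,7-dihydroxy-3-(8-hydroxy-2,2-dimethylchroman-5-yl)-4H-chromen-4-one | CC1(C)CCc2c(-c3coc4cc(O)cc(O)c4c3=O)ccc(O)c2O1 | target

**Step count**

Total: 12 steps. Longest linear sequence: 10 steps (steps 1–4 and 7–12, from 5-bromo-2-methoxyphenol); the kojic acid branch (steps 5 and 6) joins at step 7.

**Steps most likely to fail**

1. Step 11 (proposed new method). Several processes could divert it: residual light absorption by the pyranone or the product leading to photoisomerisation; dimerisation of the ketene or its capture by the product phenol; unproductive outward opening of the cyclobutenone; and a slow 6π closure onto the pyranone double bond. The fallback uses known isoflavone chemistry, sets out from boronate 6 and comes back at target 20. Commercial 2'-hydroxy-4',6'-dimethoxyacetophenone is condensed with N,N-dimethylformamide dimethyl acetal to (E)-3-(dimethylamino)-1-(2-hydroxy-4,6-dimethoxyphenyl)prop-2-en-1-one F1. Iodine-induced cyclisation of F1 should give 3-iodo-5,7-dimethoxy-4H-chromen-4-one F2. Suzuki coupling of F2 with 6 (Pd(PPh3)4, Na2CO3, DME/H2O, 80 °C) should give 5,7-dimethoxy-3-(8-methoxy-2,2-dimethylchroman-5-yl)-4H-chromen-4-one F3, and BBr3 in CH2Cl2 should then cleave the three methyl ethers to give 20.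

2. Step 10. The diazoalkane may add as a 1,3-dipole to the pyranone enone, the chlorinating agent may activate the ring carbonyl, and HCl may convert the diazoketone to the chloromethyl ketone. The fallback replaces acylation of a diazoalkane by diazo transfer; it sets out from alcohol 11 and comes back at diazoketone 14. Oxidation of 11 with MnO2 should give 5-(8-methoxy-2,2-dimethylchroman-5-yl)-4-oxo-4H-pyran-2-carbaldehyde F4. MeMgBr at –78 °C adds to the aldehyde to give racemic 2-(1-hydroxyethyl)-5-(8-methoxy-2,2-dimethylchroman-5-yl)-4H-pyran-4-one F5, and Dess–Martin periodinane gives 2-acetyl-5-(8-methoxy-2,2-dimethylchroman-5-yl)-4H-pyran-4-one F6. Detrifluoroacetylative diazo transfer then follows: LiN(SiMe3)2 and 2,2,2-trifluoroethyl trifluoroacetate at –78 °C give 4,4,4-trifluoro-1-[5-(8-methoxy-2,2-dimethylchroman-5-yl)-4-oxo-4H-pyran-2-yl]butane-1,3-dione F7, which with methanesulfonyl azide, Et3N and water in MeCN should deliver 14.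

3. Step 12. Lewis-acid ionisation of the tertiary alkyl aryl ether (opening of the dimethylchroman ring) may compete with the slower cleavage of the ethyl ether. The fallback accepts ring opening and repairs it; it sets out from 19 and comes back at 20. Excess BBr3 at room temperature is used to drive both dealkylations to completion, giving 3-[2-(3-bromo-3-methylbutyl)-3,4-dihydroxyphenyl]-5,7-dihydroxy-4H-chromen-4-one F8 (or its alkene elimination products). Catalytic p-toluenesulfonic acid in toluene at 80 °C then recloses the ring, since acid-mediated cyclisation of such side chains onto an ortho phenol is the classical way to 2,2-dimethylchromans. Only the hydroxyl that came from the chroman oxygen is ortho to the side chain, so reclosure can give only 20.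

**Further compounds**

F1 | step 11 | (E)-3-(dimethylamino)-1-(2-hydroxy-4,6-dimethoxyphenyl)prop-2-en-1-one | CN(C)/C=C/C(=O)c1c(O)cc(OC)cc1OC
F2 | step 11 | 3-iodo-5,7-dimethoxy-4H-chromen-4-one | COc1cc(OC)c2c(c1)occ(I)c2=O
F3 | step 11 | 5,7-dimethoxy-3-(8-methoxy-2,2-dimethylchroman-5-yl)-4H-chromen-4-one | COc1cc(OC)c2c(c1)occ(-c1ccc(OC)c3OC(C)(C)CCc13)c2=O
F4 | step 10 | 5-(8-methoxy-2,2-dimethylchroman-5-yl)-4-oxo-4H-pyran-2-carbaldehyde | O=Cc1cc(=O)c(-c2ccc(OC)c3OC(C)(C)CCc23)co1
F5 | step 10 | 2-(1-hydroxyethyl)-5-(8-methoxy-2,2-dimethylchroman-5-yl)-4H-pyran-4-one, racemic | CC(O)c1cc(=O)c(-c2ccc(OC)c3OC(C)(C)CCc23)co1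
F6 | step 10 | 2-acetyl-5-(8-methoxy-2,2-dimethylchroman-5-yl)-4H-pyran-4-one | CC(=O)c1cc(=O)c(-c2ccc(OC)c3OC(C)(C)CCc23)co1
F7 | step 10 | 4,4,4-trifluoro-1-[5-(8-methoxy-2,2-dimethylchroman-5-yl)-4-oxo-4H-pyran-2-yl]butane-1,3-dione | O=C(CC(=O)C(F)(F)F)c1cc(=O)c(-c2ccc(OC)c3OC(C)(C)CCc23)co1
F8 | step 12 | 3-[2-(3-bromo-3-methylbutyl)-3,4-dihydroxyphenyl]-5,7-dihydroxy-4H-chromen-4-one | CC(C)(Br)CCc1c(O)c(O)ccc1-c1coc2cc(O)cc(O)c2c1=O
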